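**Retrosynthetic overview**
1. Target 12 ⇐ C17 aldehyde 11 (Pinnick) ⇐ 17-alcohol 9 ⇐ 8(17)-methylene of pinusolidic acid 7 (hydroboration). C8 is set last, by base equilibration of the aldehyde to the equatorial position.
2. Butenolide of 7 ⇐ 16-formylfuran 3 by [4+2] cycloaddition of singlet oxygen (endoperoxide 4). Its deformylative collapse makes C16 the lactone carbonyl, and NaBH4 then removes the C15 hydroxyl.
3. 3 ⇐ (+)-lambertianic acid 1 by C16-selective Vilsmeier–Haack formylation.
4. Ring order: decalin rings A/B with C4, C5, C9 and C10 are bought in 1. The only ring built is the oxygen heterocycle (endoperoxide → butenolide); C8 is then set by the existing centres.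

Assumption: (+)-lambertianic acid (main resin acid of Pinus sibirica, sold by natural-product suppliers) is taken as the commercial chiral starting material. α/β refer to the usual labdane drawing (C20 methyl β); labdane numbering is used throughout.

**Step 1**
Reactants: 1 (+)-lambertianic acid
Product: 3 16-formyllambertianic acid, via iminium chloride 2 (not isolated)
Conditions: POCl3 (2.5 equiv), DMF, 0 °C → rt; then aq. NaOAc, 50 °C
Reagents that add atoms: N,N-dimethylformamide, CN(C)C=O (formyl carbon); water, O (aldehyde oxygen, on hydrolysis of the iminium salt)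
Why: Vilsmeier–Haack electrophilic substitution of a 3-alkylfuran goes to the α-carbon next to the alkyl group (C16), the hydrolytic work-up returns any activated carboxyl to the free acid, and no stereocentre is touched.

**Step 2**
Reactants: 3 16-formyllambertianic acid
Product: 7 pinusolidic acid, via furan endoperoxide 4 (not isolated), via hydroxybutenolide 5 (not isolated), via hydroxy acid 6 (not isolated)
Conditions: O2, hν (white LED), rose bengal (1 mol %), MeOH, 0 °C; then NaBH4, 0 °C; then 1 M HCl to pH 2, rt
Reagents that add atoms: dioxygen, O=O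
Why: Singlet oxygen adds across C15/C16 of the furan in a [4+2] cycloaddition faster than it attacks the hindered 8(17)-methylene, methanol-induced loss of the formyl group as methyl formate turns C16 into the lactone carbonyl with OH on C15, and NaBH4 reduction of the open aldehyde form followed by acid lactonisation gives the α-substituted butenolide without touching a ring stereocentre.

**Step 3**
Reactants: 7 pinusolidic acid
Product: 9 17-hydroxy-8α-H-labd-13-en-16,15-olid-19-oic acid, via alkylborane 8 (not isolated)
Conditions: 9-BBN (3 equiv), THF, 0 °C → rt; then 30 % H2O2, aq. NaOAc, 0 °C → rt (acidic work-up)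
Reagents that add atoms: hydrogen peroxide, OO
Why: Brown hydroboration–oxidation puts boron on terminal C17 and hydrogen on C8 from the α-face, away from the axial C20 methyl, while the lactone, its conjugated alkene and the acid (held as acyloxyborane) are not reduced at rt; any 8-epimer converges in step 4.

**Step 4**
Reactants: 9 17-hydroxy-8α-H-labd-13-en-16,15-olid-19-oic acid
Product: 11 17-oxo-8β-H-labd-13-en-16,15-olid-19-oic acid, via axial aldehyde 10 (not isolated)
Conditions: TEMPO (10 mol %), PhI(OAc)2 (1.2 equiv), CH2Cl2, rt; then DBU (3 equiv), CH2Cl2, rt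
Reagents that add atoms: none
Why: TEMPO/PhI(OAc)2 oxidation stops at the aldehyde, and DBU epimerises C8 through the enolate to the thermodynamic equatorial 8α-CHO (trans-diequatorial to the C9 chain, no 1,3-diaxial clash with C20), so C8 is set by the existing ring stereocentres.

**Step 5**
Reactants: 11 17-oxo-8β-H-labd-13-en-16,15-olid-19-oic acid
Product: 12 8β-H-labd-13-en-16,15-olide-17,19-dioic acid (target)
Conditions: NaClO2, NaH2PO4, 2-methyl-2-butene, t-BuOH/H2O, rt
Reagents that add atoms: sodium chlorite, [Na+].[O-]Cl=O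
Why: Pinnick (Lindgren–Kraus) oxidation converts the aldehyde to the acid under buffered, non-epimerising conditions that leave the butenolide alone, so the equatorial C8 configuration is kept.

**Compound list**
1 | (+)-lambertianic acid, 15,16-epoxylabda-8(17),13(16),14-trien-19-oic acid (4β-axial CO2H, 5α-H, 9α-H, 10β-CH3) | C[C@]12CCC[C@](C)(C(=O)O)[C@@H]1CCC(=C)[C@@H]2CCc1ccoc1 | starting material
2 | C16 dimethyliminium chloride of 1 (Vilsmeier adduct before hydrolysis) | C[C@]12CCC[C@](C)(C(=O)O)[C@@H]1CCC(=C)[C@@H]2CCc1ccoc1C=[N+](C)C.[Cl-] | intermediate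
3 | 16-formyllambertianic acid (CHO on furan C16, next to the side chain) | C[C@]12CCC[C@](C)(C(=O)O)[C@@H]1CCC(=C)[C@@H]2CCc1ccoc1C=O | intermediate
4 | furan endoperoxide: O–O bridge between C15 and C16, formyl still on C16, C13=C14 retained (mixture at the two new acetal carbons) | C[C@]12CCC[C@](C)(C(=O)O)[C@@H]1CCC(=C)[C@@H]2CCC1=CC2OOC1(C=O)O2 | intermediate
5 | 15-hydroxypinusolidic acid, 15-hydroxylabda-8(17),13-dien-16,15-olid-19-oic acid (C15 epimers) | C[C@]12CCC[C@](C)(C(=O)O)[C@@H]1CCC(=C)[C@@H]2CCC1=CC(O)OC1=O | intermediate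
6 | (13Z)-15-hydroxylabda-8(17),13-diene-16,19-dioic acid (ring-open hydroxy acid) | C[C@]12CCC[C@](C)(C(=O)O)[C@@H]1CCC(=C)[C@@H]2CC/C(C(=O)O)=C/CO | intermediate
7 | pinusolidic acid, labda-8(17),13-dien-16,15-olid-19-oic acid | C[C@]12CCC[C@](C)(C(=O)O)[C@@H]1CCC(=C)[C@@H]2CCC1=CCOC1=O | intermediate
8 | C17 B-alkyl-9-BBN adduct of 7 (8α-H), carboxyl as its 9-BBN acyloxyborane | C[C@]12CCC[C@](C)(C(=O)OB3C4CCCC3CCC4)[C@@H]1CC[C@H](CB3C4CCCC3CCC4)[C@@H]2CCC1=CCOC1=O | intermediate
9 | 17-hydroxy-8α-H-labd-13-en-16,15-olid-19-oic acid (8β, axial CH2OH) | C[C@]12CCC[C@](C)(C(=O)O)[C@@H]1CC[C@H](CO)[C@@H]2CCC1=CCOC1=O | intermediate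
10 | 17-oxo-8α-H-labd-13-en-16,15-olid-19-oic acid (8β, axial CHO) | C[C@]12CCC[C@](C)(C(=O)O)[C@@H]1CC[C@H](C=O)[C@@H]2CCC1=CCOC1=O | intermediate
11 | 17-oxo-8β-H-labd-13-en-16,15-olid-19-oic acid (8α, equatorial CHO) | C[C@]12CCC[C@](C)(C(=O)O)[C@@H]1CC[C@@H](C=O)[C@@H]2CCC1=CCOC1=O | intermediate
12 | 8β-H-labd-13-en-16,15-olide-17,19-dioic acid (8α-equatorial and 4β-axial CO2H, 5α-H, 9α-H, 10β-CH3; 4S,5R,8R,9S,10R) | C[C@]12CCC[C@](C)(C(=O)O)[C@@H]1CC[C@@H](C(=O)O)[C@@H]2CCC1=CCOC1=O | target

**Totals**
Total step count: 5. Longest linear sequence: 5.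

**Steps most likely to fail, with fallbacks**

Step 1 (Vilsmeier formylation with a free, hindered CO2H; C16 versus C15 selectivity). The acid may be held up as acyl chloride or amide, and some 15-formyl isomer is expected. The fallback sets out from 1 and returns at 3. NBS in DMF at −20 °C brominates the furan at C16 to give 16-bromolambertianic acid F1. n-BuLi (1 equiv, −78 °C) makes the lithium carboxylate and t-BuLi (2.1 equiv) exchanges bromine for lithium to give the C16-lithio lithium carboxylate F2. A DMF quench and dilute HCl work-up give 3. This replaces electrophilic formylation by halogen–metal exchange, so the carboxyl never meets a chlorinating reagent and the regiochemistry is fixed by the bromide.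

Step 2 (photooxygenation of a deactivated formylfuran next to an ene-reactive exocyclic alkene). The fallback sets out from 3 and returns at 7 without photochemistry. A Dakin-type Baeyer–Villiger oxidation (30 % H2O2, catalytic bis(2-nitrophenyl) diselenide, CH2Cl2, rt) gives the furan-2-yl formate, 16-formyloxylambertianic acid F3. Mild hydrolysis (aq. NaHCO3/THF) frees the 2-hydroxyfuran, which appears as the non-conjugated 2(3H)-furanone isomer F4. Et3N in CH2Cl2 moves the double bond into conjugation to give 7. The weak point is possible epoxidation of the 8(17)-alkene by the peroxyseleninic acid.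

Step 3 (hydroboration beside a butenolide and a free acid; over-reduction or a sluggish hindered alkene). The fallback sets out from 7 and returns at 11. mCPBA (NaHCO3, CH2Cl2, 0 °C) epoxidises only the electron-rich exocyclic alkene, from the α-face, to give the 8α,17-epoxide F5. BF3·OEt2 (CH2Cl2, −78 °C) opens it at C8 and a 1,2-hydride shift from C17 (Meinwald rearrangement) gives the C17 aldehyde as a 10/11 mixture. DBU equilibrates this to 11, and step 5 follows. No borane meets the lactone or the acid, and the alcohol stage is skipped.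

**Further compounds**
F1 | step 1 | 16-bromolambertianic acid | C[C@]12CCC[C@](C)(C(=O)O)[C@@H]1CCC(=C)[C@@H]2CCc1ccoc1Br
F2 | step 1 | C16-lithio lithium carboxylate of lambertianic acid | C[C@]12CCC[C@](C)(C(=O)O[Li])[C@@H]1CCC(=C)[C@@H]2CCc1ccoc1[Li]
F3 | step 2 | 16-formyloxylambertianic acid (furan-2-yl formate) | C[C@]12CCC[C@](C)(C(=O)O)[C@@H]1CCC(=C)[C@@H]2CCc1ccoc1OC=O
F4 | step 2 | 2(3H)-furanone isomer of 7, labda-8(17),14-dien-16,15-olid-19-oic acid (C13 epimers) | C[C@]12CCC[C@](C)(C(=O)O)[C@@H]1CCC(=C)[C@@H]2CCC1C=COC1=O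
F5 | step 3 | 8α,17-epoxylabd-13-en-16,15-olid-19-oic acid | C[C@]12CCC[C@](C)(C(=O)O)[C@@H]1CC[C@]3(CO3)[C@@H]2CCC1=CCOC1=O
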